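## Retrosynthetic overview

1. The target is opened by global acidolysis (one tert-butyl ester, three MOM ethers), then by a Heck disconnection of the aryl–vinyl bond into a 7-bromo cis-benzodioxane acid and the acrylate of a protected (R)-aryl-lactate.
2. The cis (2S,3S) pair comes from syn, enantioselective hydrogenation of a 3-aryl-1,4-benzodioxine-2-carboxylic acid.
3. The only ring that must be built, the 1,4-dioxine, closes by intramolecular oxa-Michael addition of the phenol para to Br onto the β-carbon of an α-aryloxy-β-triflyloxy cinnamate, followed by loss of triflate.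
4. The cyclisation substrate comes from Rh-carbenoid O–H insertion of a mono-PMB bromocatechol (from 5-bromosalicylaldehyde) with a diazo β-keto ester (from 3',4'-dihydroxyacetophenone). This forms O1–C2 and fixes the regiochemistry.
5. The lactate acrylate comes from Cu-catalysed opening of methyl (R)-glycidate by the aryl Grignard of MOM-protected 4-bromoguaiacol (chiral pool sets R).

Assumption: the SMILES is read literally, i.e. (2S,3S) = CO2H and aryl cis on the dioxane ring and (R) at the lactate. The hand of the Ir catalyst in step 11 is written as (Sa,S); it cannot be predicted for this substrate, so it is checked on the first run (chiral HPLC/ECD) and the mirror-image catalyst is used if the 2R,3R acid forms.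

## Route

**Step 1**
Reactants: 1 3',4'-dihydroxyacetophenone
Product: 2 1-[3,4-bis(methoxymethoxy)phenyl]ethanone
Conditions: MOMCl (2.5 equiv), iPr2NEt (3 equiv), CH2Cl2, 0 °C to rt
Reagents that add atoms: chloromethyl methyl ether (MOMCl), COCCl
Why: Williamson-type O-alkylation masks both catechol OH groups as MOM acetals, which survive base, Rh, DDQ, Pd and H2 and fall off with acid at the end.

**Step 2**
Reactants: 2 1-[3,4-bis(methoxymethoxy)phenyl]ethanone
Product: 3 methyl 3-[3,4-bis(methoxymethoxy)phenyl]-3-oxopropanoate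
Conditions: NaH (2.5 equiv), (MeO)2CO (5 equiv), toluene, 90 °C; then AcOH, 0 °C
Reagents that add atoms: dimethyl carbonate, COC(=O)OC
Why: Claisen-type C-acylation of the ketone enolate, driven by formation of the stabilised β-keto ester enolate.

**Step 3**
Reactants: 3 methyl 3-[3,4-bis(methoxymethoxy)phenyl]-3-oxopropanoate
Product: 4 methyl 2-diazo-3-[3,4-bis(methoxymethoxy)phenyl]-3-oxopropanoate
Conditions: p-ABSA (1.1 equiv), Et3N (1.5 equiv), MeCN, 0 °C to rt
Reagents that add atoms: 4-acetamidobenzenesulfonyl azide (p-ABSA), CC(=O)Nc1ccc(cc1)S(=O)(=O)N=[N+]=[N-]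
Why: Regitz diazo transfer to the doubly activated methylene is reliable for aryl β-keto esters.

**Step 4**
Reactants: 5 5-bromo-2-hydroxybenzaldehyde
Product: 6 5-bromo-2-[(4-methoxybenzyl)oxy]benzaldehyde
Conditions: PMBCl (1.1 equiv), K2CO3 (1.5 equiv), DMF, 60 °C
Reagents that add atoms: 4-methoxybenzyl chloride (PMBCl), COc1ccc(CCl)cc1
Why: Williamson etherification of the acidic salicylaldehyde OH reserves the oxygen para to Br, which later becomes O4.

**Step 5**
Reactants: 6 5-bromo-2-[(4-methoxybenzyl)oxy]benzaldehyde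
Product: 8 5-bromo-2-[(4-methoxybenzyl)oxy]phenol, via aryl formate 7 (not isolated)
Conditions: mCPBA (1.4 equiv), CH2Cl2, rt; then K2CO3 (cat.), MeOH, rt
Reagents that add atoms: meta-chloroperoxybenzoic acid (mCPBA), OOC(=O)c1cccc(Cl)c1
Why: Baeyer–Villiger (Dakin-type) oxidation with migration of the ortho-alkoxy aryl ring, then formate methanolysis, gives the free OH meta to Br, which becomes O1.

**Step 6**
Reactants: 8 5-bromo-2-[(4-methoxybenzyl)oxy]phenol; 4 methyl 2-diazo-3-[3,4-bis(methoxymethoxy)phenyl]-3-oxopropanoate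
Product: 9 methyl 2-{5-bromo-2-[(4-methoxybenzyl)oxy]phenoxy}-3-[3,4-bis(methoxymethoxy)phenyl]-3-oxopropanoate (racemic)
Conditions: Rh2(OAc)4 (1 mol%), CH2Cl2, 40 °C, slow addition of 4
Reagents that add atoms: none
Why: Rh(II)-carbenoid O–H insertion into the only free phenol forms the O1–C2 bond under neutral conditions; the C2 centre is erased in step 7.

**Step 7**
Reactants: 9 methyl 2-{5-bromo-2-[(4-methoxybenzyl)oxy]phenoxy}-3-[3,4-bis(methoxymethoxy)phenyl]-3-oxopropanoate
Product: 10 methyl 2-{5-bromo-2-[(4-methoxybenzyl)oxy]phenoxy}-3-[3,4-bis(methoxymethoxy)phenyl]-3-[(trifluoromethylsulfonyl)oxy]prop-2-enoate (E/Z mixture, used as such)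
Conditions: Tf2O (1.3 equiv), iPr2NEt (2 equiv), CH2Cl2, −78 to 0 °C
Reagents that add atoms: trifluoromethanesulfonic anhydride (Tf2O), O=S(=O)(OS(=O)(=O)C(F)(F)F)C(F)(F)F
Why: O-sulfonylation of the acidic β-keto ester enolate gives a cinnamate with a β leaving group; both alkene isomers converge in step 9.

**Step 8**
Reactants: 10 the PMB-protected enol triflate
Product: 11 methyl 2-(5-bromo-2-hydroxyphenoxy)-3-[3,4-bis(methoxymethoxy)phenyl]-3-[(trifluoromethylsulfonyl)oxy]prop-2-enoate (E/Z mixture)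
Conditions: DDQ (1.5 equiv), CH2Cl2/pH 7 buffer 10:1, 0 °C to rt
Reagents that add atoms: none
Why: Oxidative PMB cleavage is orthogonal to MOM ethers, the vinyl triflate and the aryl bromide, and frees the phenol para to Br.

**Step 9**
Reactants: 11 the phenol enol triflate
Product: 13 methyl 7-bromo-3-[3,4-bis(methoxymethoxy)phenyl]-1,4-benzodioxine-2-carboxylate, via oxa-Michael adduct enolate 12 (not isolated)
Conditions: Cs2CO3 (1.5 equiv), MeCN, 0 to 40 °C
Reagents that add atoms: none
Why: Intramolecular 6-endo-trig oxa-Michael addition of the phenoxide to the β-carbon gives ester enolate 12, which expels triflate (E1cB) irreversibly to close the dioxine ring; no stereocentre is formed.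

**Step 10**
Reactants: 13 methyl 7-bromo-3-[3,4-bis(methoxymethoxy)phenyl]-1,4-benzodioxine-2-carboxylate
Product: 14 7-bromo-3-[3,4-bis(methoxymethoxy)phenyl]-1,4-benzodioxine-2-carboxylic acid
Conditions: LiOH·H2O (3 equiv), THF/H2O 3:1, rt; then 1 M HCl to pH 3, 0 °C
Reagents that add atoms: lithium hydroxide, [Li+].[OH-]
Why: Saponification at a stage with no stereocentre gives the free acid that directs the hydrogenation.

**Step 11**
Reactants: 14 7-bromo-3-[3,4-bis(methoxymethoxy)phenyl]-1,4-benzodioxine-2-carboxylic acid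
Product: 15 (2S,3S)-7-bromo-3-[3,4-bis(methoxymethoxy)phenyl]-2,3-dihydro-1,4-benzodioxine-2-carboxylic acid (CO2H and aryl cis)
Conditions: [Ir(cod)((Sa,S)-SIPHOX)]BArF (2 mol%), H2 (10 bar), Et3N (0.5 equiv), MeOH, 45 °C
Reagents that add atoms: none
Why: Carboxylate-directed Ir-catalysed asymmetric hydrogenation adds H2 syn to one face of the tetrasubstituted C2=C3 bond, so both centres form together as the cis pair and the chiral spiro P,N ligand selects the 2S,3S face.

**Step 12**
Reactants: 16 4-bromo-2-methoxyphenol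
Product: 17 4-bromo-2-methoxy-1-(methoxymethoxy)benzene
Conditions: MOMCl (1.3 equiv), iPr2NEt (1.5 equiv), CH2Cl2, 0 °C to rt
Reagents that add atoms: chloromethyl methyl ether (MOMCl), COCCl
Why: O-alkylation gives a phenol protecting group that tolerates Grignard formation and matches the final acid deprotection.

**Step 13**
Reactants: 17 4-bromo-2-methoxy-1-(methoxymethoxy)benzene; 18 methyl (2R)-oxirane-2-carboxylate (methyl (R)-glycidate)
Product: 20 methyl (2R)-2-hydroxy-3-[3-methoxy-4-(methoxymethoxy)phenyl]propanoate, via arylmagnesium bromide 19 (not isolated)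
Conditions: Mg, THF, 50 °C; then CuI (10 mol%), 18 (0.75 equiv), THF, −40 to −20 °C; aq. NH4Cl
Reagents that add atoms: magnesium, [Mg] (held only in intermediate 19, lost on work-up)
Why: Cu(I)-catalysed SN2 opening of the epoxide at its unsubstituted CH2 outruns ester attack at low temperature and leaves the C2–O bond untouched, so the R centre is carried over from the chiral pool.

**Step 14**
Reactants: 20 methyl (2R)-2-hydroxy-3-[3-methoxy-4-(methoxymethoxy)phenyl]propanoate
Product: 21 (2R)-2-hydroxy-3-[3-methoxy-4-(methoxymethoxy)phenyl]propanoic acid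
Conditions: LiOH·H2O (2 equiv), THF/H2O 3:1, 0 °C to rt; then 1 M HCl to pH 3, 0 °C
Reagents that add atoms: lithium hydroxide, [Li+].[OH-]
Why: Mild saponification of an α-hydroxy ester proceeds without racemisation.

**Step 15**
Reactants: 21 (2R)-2-hydroxy-3-[3-methoxy-4-(methoxymethoxy)phenyl]propanoic acid
Product: 22 tert-butyl (2R)-2-hydroxy-3-[3-methoxy-4-(methoxymethoxy)phenyl]propanoate
Conditions: O-tert-butyl-N,N'-diisopropylisourea (3 equiv), CH2Cl2, rt
Reagents that add atoms: O-tert-butyl-N,N'-diisopropylisourea, CC(C)NC(=NC(C)C)OC(C)(C)C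
Why: tert-Butyl transfer from the protonated isourea to the carboxylate is neutral, leaves the alcohol and MOM ether alone, and does not activate the carbonyl, so the stereocentre is safe.

**Step 16**
Reactants: 22 tert-butyl (2R)-2-hydroxy-3-[3-methoxy-4-(methoxymethoxy)phenyl]propanoate
Product: 23 tert-butyl (2R)-2-(acryloyloxy)-3-[3-methoxy-4-(methoxymethoxy)phenyl]propanoate
Conditions: acryloyl chloride (1.3 equiv), Et3N (2 equiv), CH2Cl2, −20 to 0 °C
Reagents that add atoms: acryloyl chloride, C=CC(=O)Cl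
Why: O-acylation with an acid chloride occurs at oxygen with retention at carbon.

**Step 17**
Reactants: 15 (2S,3S)-7-bromo-3-[3,4-bis(methoxymethoxy)phenyl]-2,3-dihydro-1,4-benzodioxine-2-carboxylic acid; 23 tert-butyl (2R)-2-(acryloyloxy)-3-[3-methoxy-4-(methoxymethoxy)phenyl]propanoate
Product: 24 (2S,3S)-3-[3,4-bis(methoxymethoxy)phenyl]-7-[(E)-3-({(2R)-1-tert-butoxy-3-[3-methoxy-4-(methoxymethoxy)phenyl]-1-oxopropan-2-yl}oxy)-3-oxoprop-1-en-1-yl]-2,3-dihydro-1,4-benzodioxine-2-carboxylic acid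
Conditions: Pd2(dba)3 (2.5 mol%), [HP(t-Bu)3]BF4 (6 mol%), Cy2NMe (3 equiv), 1,4-dioxane, 50 °C
Reagents that add atoms: none
Why: Mizoroki–Heck coupling (oxidative addition, syn carbopalladation, syn β-hydride elimination) gives the E-cinnamate and joins the two halves, while 15 reacts as its carboxylate, whose C2–H is not acidic enough to epimerise.

**Step 18**
Reactants: 24 the Heck product
Product: 25 (2S,3S)-7-[(E)-3-{[(1R)-1-carboxy-2-(4-hydroxy-3-methoxyphenyl)ethyl]oxy}-3-oxoprop-1-en-1-yl]-3-(3,4-dihydroxyphenyl)-2,3-dihydro-1,4-benzodioxine-2-carboxylic acid (target)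
Conditions: TFA/CH2Cl2/H2O 45:50:5, 0 °C to rt; RP-HPLC
Reagents that add atoms: none
Why: Acidolysis removes the tert-butyl ester (alkyl–oxygen cleavage) and hydrolyses the three MOM acetals without base, so the cinnamate ester, the cis C2/C3 pair (benzylic ionisation is disfavoured by the adjacent carboxyl) and the lactate centre are kept.

## Compound list

1 | 3',4'-dihydroxyacetophenone | CC(=O)c1ccc(O)c(O)c1 | starting material
2 | 1-[3,4-bis(methoxymethoxy)phenyl]ethanone | CC(=O)c1ccc(OCOC)c(OCOC)c1 | intermediate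
3 | methyl 3-[3,4-bis(methoxymethoxy)phenyl]-3-oxopropanoate | COC(=O)CC(=O)c1ccc(OCOC)c(OCOC)c1 | intermediate
4 | methyl 2-diazo-3-[3,4-bis(methoxymethoxy)phenyl]-3-oxopropanoate | COC(=O)C(=[N+]=[N-])C(=O)c1ccc(OCOC)c(OCOC)c1 | intermediate
5 | 5-bromo-2-hydroxybenzaldehyde | O=Cc1cc(Br)ccc1O | starting material
6 | 5-bromo-2-[(4-methoxybenzyl)oxy]benzaldehyde | COc1ccc(COc2ccc(Br)cc2C=O)cc1 | intermediate
7 | 5-bromo-2-[(4-methoxybenzyl)oxy]phenyl formate (not isolated) | COc1ccc(COc2ccc(Br)cc2OC=O)cc1 | intermediate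
8 | 5-bromo-2-[(4-methoxybenzyl)oxy]phenol | COc1ccc(COc2ccc(Br)cc2O)cc1 | intermediate
9 | methyl 2-{5-bromo-2-[(4-methoxybenzyl)oxy]phenoxy}-3-[3,4-bis(methoxymethoxy)phenyl]-3-oxopropanoate (racemic) | COC(=O)C(Oc1cc(Br)ccc1OCc1ccc(OC)cc1)C(=O)c1ccc(OCOC)c(OCOC)c1 | intermediate
10 | methyl 2-{5-bromo-2-[(4-methoxybenzyl)oxy]phenoxy}-3-[3,4-bis(methoxymethoxy)phenyl]-3-[(trifluoromethylsulfonyl)oxy]prop-2-enoate (E/Z mixture) | COC(=O)C(Oc1cc(Br)ccc1OCc1ccc(OC)cc1)=C(OS(=O)(=O)C(F)(F)F)c1ccc(OCOC)c(OCOC)c1 | intermediate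
11 | methyl 2-(5-bromo-2-hydroxyphenoxy)-3-[3,4-bis(methoxymethoxy)phenyl]-3-[(trifluoromethylsulfonyl)oxy]prop-2-enoate (E/Z mixture) | COC(=O)C(Oc1cc(Br)ccc1O)=C(OS(=O)(=O)C(F)(F)F)c1ccc(OCOC)c(OCOC)c1 | intermediate
12 | ester enolate anion of methyl 7-bromo-3-[3,4-bis(methoxymethoxy)phenyl]-3-[(trifluoromethylsulfonyl)oxy]-2,3-dihydro-1,4-benzodioxine-2-carboxylate (Cs+ counter-ion, not isolated) | COC([O-])=C1Oc2cc(Br)ccc2OC1(OS(=O)(=O)C(F)(F)F)c1ccc(OCOC)c(OCOC)c1 | intermediate
13 | methyl 7-bromo-3-[3,4-bis(methoxymethoxy)phenyl]-1,4-benzodioxine-2-carboxylate | COC(=O)C1=C(c2ccc(OCOC)c(OCOC)c2)Oc2ccc(Br)cc2O1 | intermediate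
14 | 7-bromo-3-[3,4-bis(methoxymethoxy)phenyl]-1,4-benzodioxine-2-carboxylic acid | OC(=O)C1=C(c2ccc(OCOC)c(OCOC)c2)Oc2ccc(Br)cc2O1 | intermediate
15 | (2S,3S)-7-bromo-3-[3,4-bis(methoxymethoxy)phenyl]-2,3-dihydro-1,4-benzodioxine-2-carboxylic acid (cis) | OC(=O)[C@H]1Oc2cc(Br)ccc2O[C@H]1c1ccc(OCOC)c(OCOC)c1 | intermediate
16 | 4-bromo-2-methoxyphenol | COc1cc(Br)ccc1O | starting material
17 | 4-bromo-2-methoxy-1-(methoxymethoxy)benzene | COCOc1ccc(Br)cc1OC | intermediate
18 | methyl (2R)-oxirane-2-carboxylate | COC(=O)[C@H]1CO1 | starting material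
19 | [3-methoxy-4-(methoxymethoxy)phenyl]magnesium bromide (not isolated) | COCOc1ccc([Mg]Br)cc1OC | intermediate
20 | methyl (2R)-2-hydroxy-3-[3-methoxy-4-(methoxymethoxy)phenyl]propanoate | COC(=O)[C@H](O)Cc1ccc(OCOC)c(OC)c1 | intermediate
21 | (2R)-2-hydroxy-3-[3-methoxy-4-(methoxymethoxy)phenyl]propanoic acid | OC(=O)[C@H](O)Cc1ccc(OCOC)c(OC)c1 | intermediate
22 | tert-butyl (2R)-2-hydroxy-3-[3-methoxy-4-(methoxymethoxy)phenyl]propanoate | CC(C)(C)OC(=O)[C@H](O)Cc1ccc(OCOC)c(OC)c1 | intermediate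
23 | tert-butyl (2R)-2-(acryloyloxy)-3-[3-methoxy-4-(methoxymethoxy)phenyl]propanoate | CC(C)(C)OC(=O)[C@H](OC(=O)C=C)Cc1ccc(OCOC)c(OC)c1 | intermediate
24 | (2S,3S)-3-[3,4-bis(methoxymethoxy)phenyl]-7-[(E)-3-({(2R)-1-tert-butoxy-3-[3-methoxy-4-(methoxymethoxy)phenyl]-1-oxopropan-2-yl}oxy)-3-oxoprop-1-en-1-yl]-2,3-dihydro-1,4-benzodioxine-2-carboxylic acid | OC(=O)[C@H]1Oc2cc(/C=C/C(=O)O[C@H](Cc3ccc(OCOC)c(OC)c3)C(=O)OC(C)(C)C)ccc2O[C@H]1c1ccc(OCOC)c(OCOC)c1 | intermediate
25 | (2S,3S)-7-[(E)-3-{[(1R)-1-carboxy-2-(4-hydroxy-3-methoxyphenyl)ethyl]oxy}-3-oxoprop-1-en-1-yl]-3-(3,4-dihydroxyphenyl)-2,3-dihydro-1,4-benzodioxine-2-carboxylic acid | COc1cc(C[C@@H](OC(=O)/C=C/c2ccc3c(c2)O[C@H](C(=O)O)[C@H](c2ccc(O)c(O)c2)O3)C(=O)O)ccc1O | target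

## Step count and risks

Total step count: 18.
Longest linear sequence: 11 steps (1 → 2 → 3 → 4 → 9 → 10 → 11 → 13 → 14 → 15 → 24 → 25; steps 1–3, 6–11, 17, 18). That is 11/18 = 0.61 of the total.

The three steps most likely to fail:

**Step 11 (asymmetric hydrogenation of a tetrasubstituted, doubly oxygenated alkene).** Reactivity is plausible for a carboxylate-directed Ir P,N catalyst, but the level and sense of enantioselectivity are unproven. The fallback sets out from 14 and comes back at 15. Acid 14 is hydrogenated with an achiral Crabtree-type catalyst ([Ir(cod)(PCy3)(py)]BArF, H2 50 bar, CH2Cl2), which still adds syn and gives the racemic cis acid. This is 15 together with its mirror image, (2R,3R)-7-bromo-3-[3,4-bis(methoxymethoxy)phenyl]-2,3-dihydro-1,4-benzodioxine-2-carboxylic acid F3. The racemate is resolved classically by crystallising the 1-phenylethylammonium salt of 15 F4 (the amine enantiomer is chosen so that this diastereomeric salt is the less soluble one). Cold dilute acid then liberates 15.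

**Step 9 (oxa-Michael addition–elimination).** The β-carbon carries an electron-rich aryl group, and the phenoxide could instead attack sulfur and strip the triflyl group. The fallback sets out from 9 and comes back at 13. DDQ (CH2Cl2/pH 7 buffer) removes the PMB group of keto ester 9 to give methyl 2-(5-bromo-2-hydroxyphenoxy)-3-[3,4-bis(methoxymethoxy)phenyl]-3-oxopropanoate F1. The free phenol adds to the ketone to give the cyclic hemiketal methyl 7-bromo-3-hydroxy-3-[3,4-bis(methoxymethoxy)phenyl]-2,3-dihydro-1,4-benzodioxine-2-carboxylate F2. Dehydration with MsCl/Et3N (or Burgess reagent), which spares the MOM ethers, gives 13. This is ring closure by carbonyl addition and dehydration instead of conjugate addition–elimination.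

**Step 17 (Heck union of two advanced fragments).** The aryl bromide is electron-rich, a free carboxylate is present, and acrylate 23 is precious. The fallback sets out from 15 (with alcohol 22) and comes back at 25. Acid 15 is converted with O-tert-butyl-N,N'-diisopropylisourea into tert-butyl (2S,3S)-7-bromo-3-[3,4-bis(methoxymethoxy)phenyl]-2,3-dihydro-1,4-benzodioxine-2-carboxylate F5. A Heck reaction with excess acrylic acid (same Pd/P(t-Bu)3/Cy2NMe system) gives the corresponding C7 (E)-acrylic acid F6. Carbodiimide esterification (EDC·HCl, DMAP, CH2Cl2, 0 °C) with alcohol 22 gives the fully protected di-tert-butyl ester of the target skeleton F7. The same TFA/CH2Cl2/H2O treatment as in step 18 then gives 25. The fragments are thus joined by esterification instead of by C–C coupling.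

## Further compounds

F1 | step 9 | methyl 2-(5-bromo-2-hydroxyphenoxy)-3-[3,4-bis(methoxymethoxy)phenyl]-3-oxopropanoate | COC(=O)C(Oc1cc(Br)ccc1O)C(=O)c1ccc(OCOC)c(OCOC)c1
F2 | step 9 | methyl 7-bromo-3-hydroxy-3-[3,4-bis(methoxymethoxy)phenyl]-2,3-dihydro-1,4-benzodioxine-2-carboxylate (hemiketal, diastereomer mixture) | COC(=O)C1Oc2cc(Br)ccc2OC1(O)c1ccc(OCOC)c(OCOC)c1
F3 | step 11 | (2R,3R)-7-bromo-3-[3,4-bis(methoxymethoxy)phenyl]-2,3-dihydro-1,4-benzodioxine-2-carboxylic acid | OC(=O)[C@@H]1Oc2cc(Br)ccc2O[C@@H]1c1ccc(OCOC)c(OCOC)c1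
F4 | step 11 | 1-phenylethylammonium (2S,3S)-7-bromo-3-[3,4-bis(methoxymethoxy)phenyl]-2,3-dihydro-1,4-benzodioxine-2-carboxylate (single diastereomer; the SMILES omits the configuration of the amine) | CC([NH3+])c1ccccc1.[O-]C(=O)[C@H]1Oc2cc(Br)ccc2O[C@H]1c1ccc(OCOC)c(OCOC)c1
F5 | step 17 | tert-butyl (2S,3S)-7-bromo-3-[3,4-bis(methoxymethoxy)phenyl]-2,3-dihydro-1,4-benzodioxine-2-carboxylate | CC(C)(C)OC(=O)[C@H]1Oc2cc(Br)ccc2O[C@H]1c1ccc(OCOC)c(OCOC)c1
F6 | step 17 | (E)-3-{(2S,3S)-3-[3,4-bis(methoxymethoxy)phenyl]-2-(tert-butoxycarbonyl)-2,3-dihydro-1,4-benzodioxin-7-yl}prop-2-enoic acid | CC(C)(C)OC(=O)[C@H]1Oc2cc(/C=C/C(O)=O)ccc2O[C@H]1c1ccc(OCOC)c(OCOC)c1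
F7 | step 17 | tert-butyl (2S,3S)-3-[3,4-bis(methoxymethoxy)phenyl]-7-[(E)-3-({(2R)-1-tert-butoxy-3-[3-methoxy-4-(methoxymethoxy)phenyl]-1-oxopropan-2-yl}oxy)-3-oxoprop-1-en-1-yl]-2,3-dihydro-1,4-benzodioxine-2-carboxylate | CC(C)(C)OC(=O)[C@H]1Oc2cc(/C=C/C(=O)O[C@H](Cc3ccc(OCOC)c(OC)c3)C(=O)OC(C)(C)C)ccc2O[C@H]1c1ccc(OCOC)c(OCOC)c1
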